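Your closed vessel holds substrate and coupling partner at 1.00 equiv, so its charge allows target up to 100 percent. The violet flask, at 0.50 equiv, allows 50.0%, and it reads 44% at 5.00 d with substrate left over. So I take the coupling partner as the limiting reagent and let the rate follow it.

| setting | green | violet | flask |
|---|---|---|---|
| substrate | 0.10 M | 0.10 M | 0.10 M |
| coupling partner | 1 equiv | 0.50 equiv | 1.00 equiv |
| free catalyst | 0.2 mol% | 0.2 mol% | 0.2 mol% |
| remark | the very flask that is asked about, followed so far | run made earlier |  |

| run | time / d | target / % |
|---|---|---|
| green | 0.417 | 24 |
| green | 1.25 | 53 |
| green | 2.00 | 70 |
| green | 3.00 | 81 |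
| green | 5.00 | 89 |
| green | 6.00 | 94 |
| violet | 0.833 | 24 |
| violet | 1.67 | 32 |
| violet | 2.50 | 38 |
| violet | 3.00 | 41 |
| violet | 4.00 | 44 |
| violet | 5.00 | 44 |

(readings scatter by 2 percentage points)

- the numbers in the tables scatter by 2 percentage points (one standard deviation)
- reactions considered so far: substrate + catalyst intermediate A -> catalyst intermediate B; coupling partner + free catalyst -> catalyst intermediate A; coupling partner <-> dormant form; catalyst intermediate B -> free catalyst + target
- no earlier run changes the charge of free catalyst; that part of a forecast is a guess

1. apparent order in free catalyst when 30% of the substrate are converted (percent change of the rate of making target for one percent more free catalyst charged)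
2. apparent order in coupling partner when 30% of the substrate are converted (percent change of the rate of making target for one percent more coupling partner charged)

The green reading of 70% at 2.00 d gives 0.602 d⁻¹. This is the clearance constant k, the rate of making target per coupling partner not yet converted, dormant form counted. The reading of 53% at 1.25 d gives 0.604 d⁻¹, the same within scatter.

Now climb the ladder. The first rung is one catalyst turn, 0.00332 d at the start. Next comes the half-life of the partner not yet converted, 1.15 d. A turn is far shorter than that half-life, so the catalyst forms keep pace. I therefore write the rate as k·(c(coupling partner) + c(dormant form)). The last rung is the approach to the end: 6.00 d is 5.22 half-lives, and green reads 94% there.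

At 30% conversion, the same amount used up leaves 70.0% of the partner, dormant form counted. One percent more charge therefore raises the rate by 1.43 percent. That is my order in coupling partner. For free catalyst I guess 1; no earlier run changes its charge.

The forecast gives 1.37 in coupling partner and 1 in free catalyst, holding that “binding of partner to free catalyst limits turnover”.

The flask gives 1.4 in coupling partner and 1.1 in free catalyst.

    substrate + catalyst intermediate A → catalyst intermediate B (k = 0.666 L mol⁻¹ s⁻¹)
    coupling partner + free catalyst → catalyst intermediate A (k = 0.0491 L mol⁻¹ s⁻¹)
    coupling partner ⇌ dormant form (K = 0.394, k = 4.47 × 10⁻⁶ s⁻¹)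
    catalyst intermediate B → free catalyst + target (k = 0.0325 s⁻¹)

At 1.20 d in this flask, free catalyst, the resting state, is 90.7% of the catalyst charged. Use k again on this flask: at 30% conversion it gives 0.0421 M d⁻¹, and the flask's rate there is 0.0427 M d⁻¹. Then use it on the violet flask, whose charge allows 50.0%: at 2.50 d, k gives 38.9% target, and violet reads 38%.

The numbers in the tables come from a simulation for an exercise; scatter was added.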